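(The data are calculated for substances that don't exist; the scatter is artificial.)

The unit I reckon in is the equivalent-minute: equivalents of coupling partner multiplied by minutes of stirring. I call this product the exposure. While [coupling partner] stays near its charge, a step that takes partner is pseudo-first-order, so I expect flasks of like exposure to hold like amounts of first product.

| flask | substrate | coupling partner | scavenger | remark | time |
|---|---|---|---|---|---|
| alpha | 17 mM | 0.50 equiv | 1 equiv | run made earlier |  |
| eta | 17 mM | 1.1 equiv | 1 equiv | run made earlier |  |
| gamma | 17 mM | 2.8 equiv | 1 equiv | run made earlier |  |
| Saturday's | 17 mM | 0.400 equiv | 1.00 equiv |  | 8.0 min |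
| Monday's | 17 mM | 1.00 equiv | 1.00 equiv |  | 8.0 min |
| Tuesday's | 17 mM | 3.00 equiv | 1.00 equiv |  | 8.0 min |

| run | time / min | first product / % |
|---|---|---|
| alpha | 1.00 | 4.5 |
| alpha | 2.50 | 8.6 |
| alpha | 3.00 | 10.0 |
| alpha | 5.00 | 14.8 |
| alpha | 6.00 | 15.6 |
| eta | 0.417 | 4.4 |
| eta | 0.833 | 7.7 |
| eta | 1.50 | 12.5 |
| eta | 3.00 | 18.1 |
| eta | 6.00 | 20.6 |
| gamma | 0.500 | 10.2 |
| gamma | 1.33 | 18.5 |
| gamma | 2.50 | 20.5 |
| gamma | 4.00 | 19.4 |
| gamma | 6.00 | 16.7 |

(scatter of a reading: 0.5 percentage points)

- "hardly changes" means that all values lie within two and a half points (for a concentration: within two and a half percent of the largest)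

1. amount of first product at the end, in percent of the substrate charged for Saturday's, Monday's, Tuesday's, in this order
2. the shape of the row from first to last (rises all the way / falls all the way / rises, then falls / hardly changes / falls, then rises)

The readings roughly support this clock: eta at 6.60 min reads 20.6%, and gamma at its highest reading reads 20.5%. I take the exposure of that gamma reading as the crossing exposure, where use of first product catches up with its making: 7.00 min.

Two extremes bracket the flasks. At very short exposure nothing is used, so first product follows alpha's first reading in proportion, which puts Saturday's flask at 28.8%. At long exposure, in a flask charged with partner in excess of substrate as gamma's is, first product falls: gamma's last readings go from 19.4% to 16.7%. The real flasks lie under the first line, and I take the second as a rough guide for Tuesday's flask, whose charge stands beside gamma's.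

Saturday's: 3.20 min, under the crossing, beside alpha's 3.00 min: about 15.6%

Monday's: 8.00 min, just past it: about 20.5%

Tuesday's: 24.0 min, gamma's tail carried on: 13.2%

The forecast gives 14.5%, 20% and 14%, and its shape is: rises, then falls. For Tuesday's flask it stands above my figure. Its ground for the fall is gamma's decline, where “over-reaction is significant there”.

The flasks give 15.1%, 21.8% and 12.3%, and the shape is: rises, then falls.

    substrate + coupling partner → first product + released group (k = 0.100 /M/s)
    substrate + released group ⇌ idle adduct, settled at all times (K = 46.0 /M)
    coupling partner + first product → double product + released group (k = 0.220 /M/s)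
    scavenger + released group → scavenged by-product (k = 0.620 /M/s)
    coupling partner + double product ⇌ tris adduct + released group (K = 46.0, k = 0.0890 /M/s)

Saturday's flask, at 3.20 min, is under the crossing of 7.00 min, and at 8.00 min it still makes first product 2.36 times faster than it uses it. Tuesday's flask, at 24.0 min, is far past the crossing, and its partner is down to 46.0% of charge. In Tuesday's flask the consumption of coupling partner, acting together with the time allowed, is part of the reason first product stands at 12.3%. With partner held at its charge Tuesday's flask gives 6.65%, and at ten times the time it gives 1.06%.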